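In ring A (the dihydropyran: O1, C2 with two methyls, C3=C4, C5, C6) the tertiary ether carbon C6 sits next to the secondary carbinol C5; such a 1,2-dioxygenated pair is what an epoxide across C5–C6 leaves behind once the future ring oxygen has attacked C6. The whole plan hangs on this O1–C6 disconnection. A single acid-catalysed event closes ring A, builds the fully substituted C6 with inversion and uncovers the C5 hydroxyl, so one reagent-controlled epoxidation fixes both pyran stereocentres. The substrate is a Z-configured epoxy alcohol in which a tertiary carbinol is tied by a cis alkene to a trisubstituted epoxide bearing a ketal-protected (S)-3-oxocyclohexyl group; the halogens follow from that ketone.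

Key step: step 11

Remark on atom labels: the pyran is labelled O1, C2 (CMe2), C3=C4, C5 (CHOH), C6 (carbon bearing CH3 and the carbocycle); the carbocycle is C1′ (on C6) to C6′, with Cl and CH3 on C4′ and Br on C5′; systematic names number the pyran from the other side.
Assumption: the Rh/(S)-BINAP addition of step 4 is taken to follow the usual sense for aryl and alkenyl transfer to cyclohex-2-en-1-one, which gives the (S)-ketone; boronate 5 is E by CIP rules only because carbon outranks boron, its boron being cis to CH2OTBS.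

Step 1
Reactants: 1 but-2-yn-1-ol
Product: 3 (Z)-3-iodobut-2-en-1-ol, via cyclic alkenylaluminate 2 (not isolated)
Conditions: NaAlH2(OCH2CH2OCH3)2, THF, 0 °C to rt; then N-iodosuccinimide, −78 °C to 0 °C
Reagents that add atoms: N-iodosuccinimide, O=C1CCC(=O)N1I
Why: Hydroalumination–iodination: the alkoxide-directed trans-hydroalumination puts aluminium on C3 inside a five-membered aluminate, and iodinolysis of that carbon–aluminium bond with retention should leave iodine cis to CH2OH.

Step 2
Reactants: 3 (Z)-3-iodobut-2-en-1-ol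
Product: 4 (Z)-tert-butyl[(3-iodobut-2-en-1-yl)oxy]dimethylsilane
Conditions: TBSCl, imidazole, CH2Cl2, 0 °C to rt
Reagents that add atoms: tert-butyldimethylsilyl chloride, CC(C)(C)[Si](C)(C)Cl
Why: Silyl ether formation on a primary alcohol masks the hydroxyl for the borylation and the basic conjugate addition.

Step 3
Reactants: 4 (Z)-tert-butyl[(3-iodobut-2-en-1-yl)oxy]dimethylsilane
Product: 5 (E)-tert-butyldimethyl{[3-(4,4,5,5-tetramethyl-1,3,2-dioxaborolan-2-yl)but-2-en-1-yl]oxy}silane (boron cis to CH2OTBS)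
Conditions: B2pin2, PdCl2(PPh3)2 (cat.), PPh3, KOPh, toluene, 50 °C
Reagents that add atoms: bis(pinacolato)diboron, CC1(C)OB(OC1(C)C)B2OC(C)(C)C(C)(C)O2
Why: Miyaura borylation of an alkenyl iodide: oxidative addition to zerovalent palladium, phenoxide-assisted transmetallation and reductive elimination all retain the alkene geometry, so boron should take the place of iodine.

Step 4
Reactants: 5 (E)-tert-butyldimethyl{[3-(4,4,5,5-tetramethyl-1,3,2-dioxaborolan-2-yl)but-2-en-1-yl]oxy}silane and 6 cyclohex-2-en-1-one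
Product: 7 (S)-3-[(Z)-4-(tert-butyldimethylsilyloxy)but-2-en-2-yl]cyclohexan-1-one
Conditions: [Rh(OH)(C8H12)]2 (C8H12 = cycloocta-1,5-diene, cat.), (S)-BINAP, KOH (0.3 equiv), dioxane/H2O 10:1, 40 °C
Reagents that add atoms: none
Why: Hayashi–Miyaura asymmetric 1,4-addition: transmetallation from boron gives an alkenylrhodium species (monovalent rhodium) that adds to the enone face selected by (S)-BINAP, which should set C1′ as S while the alkene geometry is carried over unchanged.

Step 5
Reactants: 7 (S)-3-[(Z)-4-(tert-butyldimethylsilyloxy)but-2-en-2-yl]cyclohexan-1-one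
Product: 8 tert-butyldimethyl{[(Z)-3-((S)-1,4-dioxaspiro[4.5]decan-7-yl)but-2-en-1-yl]oxy}silane
Conditions: Me3SiOCH2CH2OSiMe3, Me3SiOTf (cat.), CH2Cl2, −78 °C
Reagents that add atoms: 1,2-bis(trimethylsilyloxy)ethane, C[Si](C)(C)OCCO[Si](C)(C)C
Why: Noyori ketalisation under aprotic, low-temperature conditions converts the ketone into the dioxolane without touching the allylic silyl ether or the trisubstituted alkene.

Step 6
Reactants: 8 tert-butyldimethyl{[(Z)-3-((S)-1,4-dioxaspiro[4.5]decan-7-yl)but-2-en-1-yl]oxy}silane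
Product: 9 (Z)-3-[(S)-1,4-dioxaspiro[4.5]decan-7-yl]but-2-en-1-ol
Conditions: Bu4NF, THF, 0 °C to rt
Reagents that add atoms: none
Why: Fluoride-induced desilylation frees the allylic hydroxyl that must direct the epoxidation, and the ketal is inert to fluoride.

Step 7
Reactants: 9 (Z)-3-[(S)-1,4-dioxaspiro[4.5]decan-7-yl]but-2-en-1-ol
Product: 10 [(2R,3S)-3-methyl-3-((S)-1,4-dioxaspiro[4.5]decan-7-yl)oxiran-2-yl]methanol
Conditions: Ti(OiPr)4 (0.2 equiv), D-(−)-diethyl tartrate (0.25 equiv), t-BuOOH, 4 Å MS, CH2Cl2, −20 °C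
Reagents that add atoms: tert-butyl hydroperoxide, CC(C)(C)OO
Why: Sharpless asymmetric epoxidation: with D-(−)-tartrate the titanium-bound hydroperoxide should reach the face of this nerol-type Z allylic alcohol that gives the (2R,3S)-epoxy alcohol, the reagent overriding the weak bias of the remote C1′ centre, so both future pyran stereocentres are set here.

Step 8
Reactants: 10 [(2R,3S)-3-methyl-3-((S)-1,4-dioxaspiro[4.5]decan-7-yl)oxiran-2-yl]methanol
Product: 11 (2S,3S)-3-methyl-3-[(S)-1,4-dioxaspiro[4.5]decan-7-yl]oxirane-2-carbaldehyde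
Conditions: TEMPO (cat.), PhI(OAc)2, CH2Cl2, rt
Reagents that add atoms: none
Why: Oxoammonium (TEMPO) oxidation takes the primary alcohol to the aldehyde under near-neutral conditions that spare epoxide and ketal, and an epoxy aldehyde resists epimerisation (the descriptor at C2 changes only because CHO outranks C3).

Step 9
Reactants: 11 (2S,3S)-3-methyl-3-[(S)-1,4-dioxaspiro[4.5]decan-7-yl]oxirane-2-carbaldehyde and 12 methyl bis(2,2,2-trifluoroethyl)phosphonoacetate
Product: 13 methyl (Z)-3-[(2R,3S)-3-methyl-3-((S)-1,4-dioxaspiro[4.5]decan-7-yl)oxiran-2-yl]prop-2-enoate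
Conditions: KN(SiMe3)2, 18-crown-6, THF, −78 °C
Reagents that add atoms: none
Why: Still–Gennari olefination: the trifluoroethyl phosphonate anion with a dissociated potassium ion eliminates rapidly and irreversibly from the first-formed adduct, which should give the Z enoate.

Step 10
Reactants: 13 methyl (Z)-3-[(2R,3S)-3-methyl-3-((S)-1,4-dioxaspiro[4.5]decan-7-yl)oxiran-2-yl]prop-2-enoate
Product: 15 (Z)-2-methyl-4-[(2R,3S)-3-methyl-3-((S)-1,4-dioxaspiro[4.5]decan-7-yl)oxiran-2-yl]but-3-en-2-ol, via Z-methyl enone 14 (not isolated)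
Conditions: MeLi (2.5 equiv), THF, −78 °C; then H2O at −78 °C
Reagents that add atoms: methyllithium, [Li]C
Why: Double 1,2-addition of an organolithium to an ester gives the tertiary carbinol, and the cold quench should keep the lithium alkoxide from opening the epoxide under basic conditions.

Step 11
Reactants: 15 (Z)-2-methyl-4-[(2R,3S)-3-methyl-3-((S)-1,4-dioxaspiro[4.5]decan-7-yl)oxiran-2-yl]but-3-en-2-ol
Product: 16 (2R,3R)-2,6,6-trimethyl-2-[(S)-1,4-dioxaspiro[4.5]decan-7-yl]-3,6-dihydro-2H-pyran-3-ol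
Conditions: (1S)-(+)-camphor-10-sulfonic acid (0.1 equiv), CH2Cl2, −20 °C to 0 °C
Reagents that add atoms: none
Why: The sulfonic acid activates the epoxide oxygen; the C6–O bond, at the only epoxide carbon with three carbon substituents, stretches first, and the C2 hydroxyl, which the cis C3=C4 alkene parks next to C6, displaces it from the rear in a loose SN2 transition state, so that O1–C6 forms as the C5 oxygen is released as a hydroxyl. The closest known reaction type is the acid-catalysed, endo-selective hydroxy-epoxide cyclisation of trisubstituted epoxides at their more substituted carbon, which delivers tetrahydropyrans with inversion. The dihydropyran ring (O1, C2, C3, C4, C5, C6) closes in the 6-endo-tet mode. C6 is formed as R by inversion of the S epoxide carbon and is therefore controlled by the epoxide installed in step 7, whereas C5 is untouched and stays R. Two selectivities are needed: C6 over the 5-exo site C5, secured by the tertiary nature of C6 and by the fact that the ring-forming trajectory to C5 lies in the plane of the alkene, where the π bond cannot stabilise the breaking C5–O bond; and concerted displacement over free ionisation, secured by a catalytic acid in cold, non-ionising CH2Cl2.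

Step 12
Reactants: 16 (2R,3R)-2,6,6-trimethyl-2-[(S)-1,4-dioxaspiro[4.5]decan-7-yl]-3,6-dihydro-2H-pyran-3-ol
Product: 17 tert-butyldimethyl{[(2R,3R)-2,6,6-trimethyl-2-((S)-1,4-dioxaspiro[4.5]decan-7-yl)-3,6-dihydro-2H-pyran-3-yl]oxy}silane
Conditions: TBSOTf, 2,6-lutidine, CH2Cl2, 0 °C
Reagents that add atoms: tert-butyldimethylsilyl trifluoromethanesulfonate, CC(C)(C)[Si](C)(C)OS(=O)(=O)C(F)(F)F
Why: Silyl ether formation with the reactive silyl triflate protects the hindered secondary allylic alcohol against the enolate, hydride and triflation chemistry that follows.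

Step 13
Reactants: 17 tert-butyldimethyl{[(2R,3R)-2,6,6-trimethyl-2-((S)-1,4-dioxaspiro[4.5]decan-7-yl)-3,6-dihydro-2H-pyran-3-yl]oxy}silane
Product: 18 (S)-3-[(2R,3R)-3-(tert-butyldimethylsilyloxy)-2,6,6-trimethyl-3,6-dihydro-2H-pyran-2-yl]cyclohexan-1-one
Conditions: PPTS, acetone/H2O 4:1, 50 °C
Reagents that add atoms: water, O
Why: Mild acid-catalysed ketal hydrolysis returns the ring ketone, and the hindered silyl ether and the tertiary allylic ether should tolerate the buffered pyridinium acid.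

Step 14
Reactants: 18 (S)-3-[(2R,3R)-3-(tert-butyldimethylsilyloxy)-2,6,6-trimethyl-3,6-dihydro-2H-pyran-2-yl]cyclohexan-1-one
Product: 20 (5S)-2-chloro-5-[(2R,3R)-3-(tert-butyldimethylsilyloxy)-2,6,6-trimethyl-3,6-dihydro-2H-pyran-2-yl]cyclohexan-1-one (both C2 epimers), via trimethylsilyl enol ether 19 (not isolated)
Conditions: LiN(iPr)2, Me3SiCl, THF, −78 °C; then N-chlorosuccinimide, THF, 0 °C
Reagents that add atoms: N-chlorosuccinimide, O=C1CCC(=O)N1Cl
Why: Kinetic enol silane formation takes the α-hydrogen on the side remote from the bulky C1′ substituent, and electrophilic α-chlorination of that enol ether puts chlorine on C4′ (its configuration is irrelevant because step 15 erases it).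

Step 15
Reactants: 20 (5S)-2-chloro-5-[(2R,3R)-3-(tert-butyldimethylsilyloxy)-2,6,6-trimethyl-3,6-dihydro-2H-pyran-2-yl]cyclohexan-1-one
Product: 22 (2S,5S)-2-chloro-2-methyl-5-[(2R,3R)-3-(tert-butyldimethylsilyloxy)-2,6,6-trimethyl-3,6-dihydro-2H-pyran-2-yl]cyclohexan-1-one, via lithium chloro enolate 21 (not isolated)
Conditions: LiN(SiMe3)2 (1.05 equiv), THF, −78 °C; then MeI, DMPU, −78 °C to −20 °C
Reagents that add atoms: iodomethane, CI
Why: Enolate alkylation: the more acidic C4′–H is removed, and the tetrasubstituted chloro enolate should be methylated on its axial face through a chair-like transition state, placing CH3 cis to the equatorial C1′ substituent and chlorine equatorial (C4′ S).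

Step 16
Reactants: 22 (2S,5S)-2-chloro-2-methyl-5-[(2R,3R)-3-(tert-butyldimethylsilyloxy)-2,6,6-trimethyl-3,6-dihydro-2H-pyran-2-yl]cyclohexan-1-one
Product: 23 (1R,2S,5S)-2-chloro-2-methyl-5-[(2R,3R)-3-(tert-butyldimethylsilyloxy)-2,6,6-trimethyl-3,6-dihydro-2H-pyran-2-yl]cyclohexan-1-ol
Conditions: LiBH(s-Bu)3, THF, −78 °C; then H2O
Reagents that add atoms: none
Why: Bulky-hydride ketone reduction: the trialkylborohydride attacks from the equatorial direction, away from the 1,3-diaxial hydrogens, and should give the axial alcohol cis to chlorine (C5′ R), an arrangement that cannot close to an epoxide.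

Step 17
Reactants: 23 (1R,2S,5S)-2-chloro-2-methyl-5-[(2R,3R)-3-(tert-butyldimethylsilyloxy)-2,6,6-trimethyl-3,6-dihydro-2H-pyran-2-yl]cyclohexan-1-ol
Product: 25 {[(2R,3R)-2-((1S,3S,4S)-3-bromo-4-chloro-4-methylcyclohexyl)-2,6,6-trimethyl-3,6-dihydro-2H-pyran-3-yl]oxy}(tert-butyl)dimethylsilane, via axial triflate 24 (not isolated)
Conditions: Tf2O, pyridine, CH2Cl2, −30 °C; then Bu4NBr, toluene, 0 °C to rt
Reagents that add atoms: tetrabutylammonium bromide, [Br-].CCCC[N+](CCCC)(CCCC)CCCC
Why: Triflation followed by SN2 displacement with soluble bromide inverts C5′, turning the axial oxygen into the equatorial bromide (C5′ S), while the electron-withdrawing chlorine on C4′ disfavours ionisation and rearrangement.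

Step 18
Reactants: 25 {[(2R,3R)-2-((1S,3S,4S)-3-bromo-4-chloro-4-methylcyclohexyl)-2,6,6-trimethyl-3,6-dihydro-2H-pyran-3-yl]oxy}(tert-butyl)dimethylsilane
Product: 26 (2R,3R)-2-[(1S,3S,4S)-3-bromo-4-chloro-4-methylcyclohexyl]-2,6,6-trimethyl-3,6-dihydro-2H-pyran-3-ol
Conditions: HF·pyridine, THF/pyridine, 0 °C to rt
Reagents that add atoms: none
Why: Fluoride-mediated desilylation under buffered, non-basic conditions frees the C5 hydroxyl without base-induced loss of HBr or HCl.

Compound list
1 | but-2-yn-1-ol | CC#CCO | starting material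
2 | sodium 2,2-bis(2-methoxyethoxy)-3-methyl-2,5-dihydro-1,2-oxaaluminol-2-uide (cyclic alkenylaluminate) | CC1=CCO[Al-]1(OCCOC)OCCOC.[Na+] | intermediate (not isolated)
3 | (Z)-3-iodobut-2-en-1-ol | C/C(I)=C/CO | intermediate
4 | (Z)-tert-butyl[(3-iodobut-2-en-1-yl)oxy]dimethylsilane | C/C(I)=C/CO[Si](C)(C)C(C)(C)C | intermediate
5 | (E)-tert-butyldimethyl{[3-(4,4,5,5-tetramethyl-1,3,2-dioxaborolan-2-yl)but-2-en-1-yl]oxy}silane, boron cis to CH2OTBS | C/C(B1OC(C)(C)C(C)(C)O1)=C/CO[Si](C)(C)C(C)(C)C | intermediate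
6 | cyclohex-2-en-1-one | O=C1C=CCCC1 | starting material
7 | (S)-3-[(Z)-4-(tert-butyldimethylsilyloxy)but-2-en-2-yl]cyclohexan-1-one | CC(C)(C)[Si](C)(C)OC/C=C(C)\[C@H]1CCCC(=O)C1 | intermediate
8 | tert-butyldimethyl{[(Z)-3-((S)-1,4-dioxaspiro[4.5]decan-7-yl)but-2-en-1-yl]oxy}silane | CC(C)(C)[Si](C)(C)OC/C=C(C)\[C@H]1CCCC2(C1)OCCO2 | intermediate
9 | (Z)-3-[(S)-1,4-dioxaspiro[4.5]decan-7-yl]but-2-en-1-ol | OC/C=C(C)\[C@H]1CCCC2(C1)OCCO2 | intermediate
10 | [(2R,3S)-3-methyl-3-((S)-1,4-dioxaspiro[4.5]decan-7-yl)oxiran-2-yl]methanol | OC[C@H]1O[C@@]1(C)[C@H]2CCCC3(C2)OCCO3 | intermediate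
11 | (2S,3S)-3-methyl-3-[(S)-1,4-dioxaspiro[4.5]decan-7-yl]oxirane-2-carbaldehyde | O=C[C@H]1O[C@@]1(C)[C@H]2CCCC3(C2)OCCO3 | intermediate
12 | methyl bis(2,2,2-trifluoroethyl)phosphonoacetate | COC(=O)CP(=O)(OCC(F)(F)F)OCC(F)(F)F | starting material
13 | methyl (Z)-3-[(2R,3S)-3-methyl-3-((S)-1,4-dioxaspiro[4.5]decan-7-yl)oxiran-2-yl]prop-2-enoate | COC(=O)/C=C\[C@H]1O[C@@]1(C)[C@H]2CCCC3(C2)OCCO3 | intermediate
14 | (Z)-4-[(2R,3S)-3-methyl-3-((S)-1,4-dioxaspiro[4.5]decan-7-yl)oxiran-2-yl]but-3-en-2-one | CC(=O)/C=C\[C@H]1O[C@@]1(C)[C@H]2CCCC3(C2)OCCO3 | intermediate (not isolated)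
15 | (Z)-2-methyl-4-[(2R,3S)-3-methyl-3-((S)-1,4-dioxaspiro[4.5]decan-7-yl)oxiran-2-yl]but-3-en-2-ol | CC(C)(O)/C=C\[C@H]1O[C@@]1(C)[C@H]2CCCC3(C2)OCCO3 | intermediate (key-step precursor)
16 | (2R,3R)-2,6,6-trimethyl-2-[(S)-1,4-dioxaspiro[4.5]decan-7-yl]-3,6-dihydro-2H-pyran-3-ol | CC1(C)C=C[C@@H](O)[C@@](C)([C@H]2CCCC3(C2)OCCO3)O1 | intermediate (key-step product)
17 | tert-butyldimethyl{[(2R,3R)-2,6,6-trimethyl-2-((S)-1,4-dioxaspiro[4.5]decan-7-yl)-3,6-dihydro-2H-pyran-3-yl]oxy}silane | CC1(C)C=C[C@@H](O[Si](C)(C)C(C)(C)C)[C@@](C)([C@H]2CCCC3(C2)OCCO3)O1 | intermediate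
18 | (S)-3-[(2R,3R)-3-(tert-butyldimethylsilyloxy)-2,6,6-trimethyl-3,6-dihydro-2H-pyran-2-yl]cyclohexan-1-one | CC1(C)C=C[C@@H](O[Si](C)(C)C(C)(C)C)[C@@](C)([C@H]2CCCC(=O)C2)O1 | intermediate
19 | tert-butyldimethyl{[(2R,3R)-2,6,6-trimethyl-2-((S)-3-(trimethylsilyloxy)cyclohex-3-en-1-yl)-3,6-dihydro-2H-pyran-3-yl]oxy}silane | CC1(C)C=C[C@@H](O[Si](C)(C)C(C)(C)C)[C@@](C)([C@H]2CCC=C(O[Si](C)(C)C)C2)O1 | intermediate (not isolated)
20 | (5S)-2-chloro-5-[(2R,3R)-3-(tert-butyldimethylsilyloxy)-2,6,6-trimethyl-3,6-dihydro-2H-pyran-2-yl]cyclohexan-1-one, both C2 epimers | CC1(C)C=C[C@@H](O[Si](C)(C)C(C)(C)C)[C@@](C)([C@H]2CCC(Cl)C(=O)C2)O1 | intermediate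
21 | lithium (S)-2-chloro-5-[(2R,3R)-3-(tert-butyldimethylsilyloxy)-2,6,6-trimethyl-3,6-dihydro-2H-pyran-2-yl]cyclohex-1-en-1-olate | CC1(C)C=C[C@@H](O[Si](C)(C)C(C)(C)C)[C@@](C)([C@H]2CCC(Cl)=C(O[Li])C2)O1 | intermediate (not isolated)
22 | (2S,5S)-2-chloro-2-methyl-5-[(2R,3R)-3-(tert-butyldimethylsilyloxy)-2,6,6-trimethyl-3,6-dihydro-2H-pyran-2-yl]cyclohexan-1-one | CC1(C)C=C[C@@H](O[Si](C)(C)C(C)(C)C)[C@@](C)([C@H]2CC[C@](C)(Cl)C(=O)C2)O1 | intermediate
23 | (1R,2S,5S)-2-chloro-2-methyl-5-[(2R,3R)-3-(tert-butyldimethylsilyloxy)-2,6,6-trimethyl-3,6-dihydro-2H-pyran-2-yl]cyclohexan-1-ol | CC1(C)C=C[C@@H](O[Si](C)(C)C(C)(C)C)[C@@](C)([C@H]2CC[C@](C)(Cl)[C@H](O)C2)O1 | intermediate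
24 | (1R,2S,5S)-2-chloro-2-methyl-5-[(2R,3R)-3-(tert-butyldimethylsilyloxy)-2,6,6-trimethyl-3,6-dihydro-2H-pyran-2-yl]cyclohexyl trifluoromethanesulfonate | CC1(C)C=C[C@@H](O[Si](C)(C)C(C)(C)C)[C@@](C)([C@H]2CC[C@](C)(Cl)[C@H](OS(=O)(=O)C(F)(F)F)C2)O1 | intermediate (not isolated)
25 | {[(2R,3R)-2-((1S,3S,4S)-3-bromo-4-chloro-4-methylcyclohexyl)-2,6,6-trimethyl-3,6-dihydro-2H-pyran-3-yl]oxy}(tert-butyl)dimethylsilane | CC1(C)C=C[C@@H](O[Si](C)(C)C(C)(C)C)[C@@](C)([C@H]2CC[C@](C)(Cl)[C@@H](Br)C2)O1 | intermediate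
26 | (2R,3R)-2-[(1S,3S,4S)-3-bromo-4-chloro-4-methylcyclohexyl]-2,6,6-trimethyl-3,6-dihydro-2H-pyran-3-ol | CC1(C)C=C[C@@H](O)[C@@](C)([C@H]2CC[C@](C)(Cl)[C@@H](Br)C2)O1 | target

Total step count: 18. Longest linear sequence: 18 steps, from 1 to 26; 6 and 12 enter as purchased materials.

Steps most likely to fail

Step 17 (bromide for oxygen at C5′). The bromide has to approach C5′ past the axial C4′ methyl group, a neopentyl-type trajectory. Substitution may therefore be outrun by E2 loss of the triflate towards C6′, or by ionisation with methyl migration. The fallback replaces substitution by a bromonium route and sets out from ketone 18. Kinetic methylation (LiN(iPr)2, then MeI, THF, −78 °C) on the side away from C1′ would give the 2-methyl ketone F1. Tf2O with 2,6-di-tert-butyl-4-methylpyridine would give the more substituted enol triflate F2. Palladium-catalysed formate reduction (Pd(OAc)2, PPh3, Bu3N, HCO2H, DMF) would give the trisubstituted cyclohexene F3. Anti addition of BrCl (Bu4NBrCl2, CH2Cl2, −20 °C), with chloride opening the bromonium ion at the tertiary C4′, would give 25 from the bromonium ion formed cis to C1′. The adduct from the other face, the trans-diaxial isomer that such additions normally prefer, would have to be separated; this is why the sequence is the reserve and not the main line. The route is rejoined at 25.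

Step 15 (methylation of the chloro enolate). Deprotonation at C6′ instead of C4′ would open a Favorskii-type ring contraction. O-methylation and poor axial-versus-equatorial facial selectivity are further ways to lose material. The fallback generates the enolate regiospecifically without an amide base and sets out from 20. Soft enolisation (Me3SiOTf, Et3N, CH2Cl2, 0 °C) would give the chlorine-bearing enol silane F4. Anhydrous benzyltrimethylammonium fluoride with MeI in THF would then release the enolate only at C4′, in the presence of the electrophile. The route is rejoined at 22.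

Step 11 (key cyclisation). The tethered hydroxyl may attack C5 in the 5-exo mode. Alternatively the epoxide or the tertiary allylic carbinol may ionise before ring closure, with loss of configuration at C6 or rearrangement. The fallback closes ring A at O1–C2 instead and sets out from ester 13, which has no tethered hydroxyl. Acetolysis of the epoxide (AcOH, 40 °C) at the tertiary carbon with inversion, followed by lactonisation of the freed C5 hydroxyl onto the Z ester, would give the acetoxy butenolide F5. Excess MeLi (THF, −78 °C to 0 °C) would open the lactone and remove the acetate to give the triol F6. TBSCl and imidazole in DMF would silylate the only secondary hydroxyl to give the silyl ether F7. Catalytic PPTS in CH2Cl2 would ionise the tertiary allylic carbinol, and the C6 hydroxyl would capture the cation at C2, which is not a stereocentre. The route is rejoined at 17.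

Further compounds
F1 | step 17 | (5S)-2-methyl-5-[(2R,3R)-3-(tert-butyldimethylsilyloxy)-2,6,6-trimethyl-3,6-dihydro-2H-pyran-2-yl]cyclohexan-1-one, both C2 epimers | CC1(C)C=C[C@@H](O[Si](C)(C)C(C)(C)C)[C@@](C)([C@H]2CCC(C)C(=O)C2)O1
F2 | step 17 | (S)-2-methyl-5-[(2R,3R)-3-(tert-butyldimethylsilyloxy)-2,6,6-trimethyl-3,6-dihydro-2H-pyran-2-yl]cyclohex-1-en-1-yl trifluoromethanesulfonate | CC1(C)C=C[C@@H](O[Si](C)(C)C(C)(C)C)[C@@](C)([C@H]2CCC(C)=C(OS(=O)(=O)C(F)(F)F)C2)O1
F3 | step 17 | tert-butyldimethyl{[(2R,3R)-2,6,6-trimethyl-2-((S)-4-methylcyclohex-3-en-1-yl)-3,6-dihydro-2H-pyran-3-yl]oxy}silane | CC1(C)C=C[C@@H](O[Si](C)(C)C(C)(C)C)[C@@](C)([C@H]2CCC(C)=CC2)O1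
F4 | step 15 | tert-butyl{[(2R,3R)-2-((S)-4-chloro-3-(trimethylsilyloxy)cyclohex-3-en-1-yl)-2,6,6-trimethyl-3,6-dihydro-2H-pyran-3-yl]oxy}dimethylsilane | CC1(C)C=C[C@@H](O[Si](C)(C)C(C)(C)C)[C@@](C)([C@H]2CCC(Cl)=C(O[Si](C)(C)C)C2)O1
F5 | step 11 | (R)-1-[(S)-1,4-dioxaspiro[4.5]decan-7-yl]-1-[(R)-5-oxo-2,5-dihydrofuran-2-yl]ethyl acetate | O=C1C=C[C@@H](O1)[C@](C)(OC(C)=O)[C@H]2CCCC3(C2)OCCO3
F6 | step 11 | (3Z,5R,6R)-6-[(S)-1,4-dioxaspiro[4.5]decan-7-yl]-2-methylhept-3-ene-2,5,6-triol | CC(C)(O)/C=C\[C@@H](O)[C@](C)(O)[C@H]1CCCC2(C1)OCCO2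
F7 | step 11 | (3Z,5R,6R)-5-(tert-butyldimethylsilyloxy)-6-[(S)-1,4-dioxaspiro[4.5]decan-7-yl]-2-methylhept-3-ene-2,6-diol | CC(C)(O)/C=C\[C@@H](O[Si](C)(C)C(C)(C)C)[C@](C)(O)[C@H]1CCCC2(C1)OCCO2
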